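**Retrosynthetic overview**

- Feature: in ring C, C4 (the ketone) and C3 (the carbon that carries ring B) are both carbonyl-derived carbons. The C3–C4 bond is therefore made by polarity reversal: the ring A aldehyde carbon (future C4) adds as an acyl anion to a ring B aryl ketone carbon (future C3) held by the O1–C2 tether.
- Target 15 ⇒ (C2=C3 dehydration, loss of two MOM groups) 3-hydroxychroman-4-one 13 ⇒ (C3–C4, carbene-catalysed crossed benzoin) keto-aldehyde 12 ⇒ (O1–C2, Williamson) phenol aldehyde 4 + bromomethyl ketone 11.
- 4 comes from 5-methoxyresorcinol 1 (formylation, O4 protection). 11 comes from 3,4-dihydroxyacetophenone 5 and 3-chloro-3-methylbut-1-yne 6 (O-propargylation, protection, Claisen/electrocyclisation, α-bromination); starting from the acetophenone avoids a methyl addition and an oxidation.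
- Ring order: ring A and the benzene ring of ring B are bought; the pyran ring fused to ring B is made first (step 5); ring C is closed in step 8 and becomes the pyranone in step 9.

Key step: step 8

Assumption: the target is achiral, so the C3 carbinol of 13 is carried as a racemate; in step 9 acetal cleavage is taken to run ahead of dehydration (the opposite order would lead to the same product).

**Route**

Step 1
Reactants: 1 5-methoxyresorcinol (5-methoxybenzene-1,3-diol)
Product: 3 2,4-dihydroxy-6-methoxybenzaldehyde, via aryl iminium chloride 2 (not isolated)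
Conditions: POCl3, DMF, EtOAc, 0 °C → rt; then H2O, 50 °C
Reagents that add atoms: N,N-dimethylformamide (DMF), CN(C)C=O; water, O
Why: Vilsmeier–Haack formylation should go mainly to the two equivalent ring positions that lie para to one hydroxyl and between the other hydroxyl and the methoxy group, and hydrolysis of iminium salt 2 releases the aldehyde; the minor isomer formylated between the two hydroxyls would be removed by crystallisation or chromatography.

Step 2
Reactants: 3 2,4-dihydroxy-6-methoxybenzaldehyde
Product: 4 2-hydroxy-6-methoxy-4-(methoxymethoxy)benzaldehyde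
Conditions: MOMCl (1.05 equiv), i-Pr2NEt, CH2Cl2, 0 °C
Reagents that add atoms: chloromethyl methyl ether (MOMCl), COCCl
Why: Chemoselective O-alkylation (MOM ether formation) should take place at the free and more acidic hydroxyl para to the formyl group, because the ortho hydroxyl is tied up in a hydrogen bond to the aldehyde.

Step 3
Reactants: 5 3,4-dihydroxyacetophenone [1-(3,4-dihydroxyphenyl)ethanone]; 6 3-chloro-3-methylbut-1-yne
Product: 7 1-{3-hydroxy-4-[(2-methylbut-3-yn-2-yl)oxy]phenyl}ethanone
Conditions: K2CO3 (1.0 equiv), KI (cat.), CuI (cat.), DMF, N2, 45 °C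
Reagents that add atoms: none
Why: Copper-assisted Williamson-type O-propargylation with a tertiary propargylic chloride should occur at O4, since one equivalent of carbonate ionises mainly the hydroxyl para to the acetyl group, the more acidic of the two.

Step 4
Reactants: 7 1-{3-hydroxy-4-[(2-methylbut-3-yn-2-yl)oxy]phenyl}ethanone
Product: 8 1-{3-(methoxymethoxy)-4-[(2-methylbut-3-yn-2-yl)oxy]phenyl}ethanone
Conditions: MOMCl, i-Pr2NEt, CH2Cl2, 0 °C → rt
Reagents that add atoms: chloromethyl methyl ether (MOMCl), COCCl
Why: Standard MOM ether formation on the one remaining phenol gives an acetal that survives the heat of step 5, the base of steps 6–8, and falls off in the final acid step.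

Step 5
Reactants: 8 1-{3-(methoxymethoxy)-4-[(2-methylbut-3-yn-2-yl)oxy]phenyl}ethanone
Product: 9 1-[8-(methoxymethoxy)-2,2-dimethyl-2H-chromen-6-yl]ethanone
Conditions: PhNEt2, 190 °C
Reagents that add atoms: none
Why: Aromatic propargyl Claisen rearrangement to the only free ortho carbon, followed by enolisation, [1,5]-hydrogen shift and 6π oxa-electrocyclisation, should give the 2,2-dimethyl-2H-chromene with a single possible ring fusion because the other ortho carbon carries the MOM ether.

Step 6
Reactants: 9 1-[8-(methoxymethoxy)-2,2-dimethyl-2H-chromen-6-yl]ethanone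
Product: 11 2-bromo-1-[8-(methoxymethoxy)-2,2-dimethyl-2H-chromen-6-yl]ethanone, via trimethylsilyl enol ether 10 (not isolated)
Conditions: LiN(SiMe3)2, Me3SiCl, THF, −78 °C; volatiles removed; then NBS, THF, −78 → 0 °C
Reagents that add atoms: N-bromosuccinimide (NBS), O=C1CCC(=O)N1Br
Why: Kinetic enolate silylation followed by electrophilic bromination of the silyl enol ether should give clean monobromination at the methyl carbon, since the enol ether is far more nucleophilic than the chromene double bond or the acyl-deactivated arene at low temperature.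

Step 7
Reactants: 4 2-hydroxy-6-methoxy-4-(methoxymethoxy)benzaldehyde; 11 2-bromo-1-[8-(methoxymethoxy)-2,2-dimethyl-2H-chromen-6-yl]ethanone
Product: 12 2-{2-[8-(methoxymethoxy)-2,2-dimethyl-2H-chromen-6-yl]-2-oxoethoxy}-6-methoxy-4-(methoxymethoxy)benzaldehyde
Conditions: K2CO3, acetone, rt
Reagents that add atoms: none
Why: Williamson ether synthesis by fast SN2 displacement of the α-keto bromide by the phenoxide should form the O1–C2 tether, and carbonate in acetone at room temperature is mild enough to leave the product short of the aldol condensation to a benzofuran (Rap–Stoermer reaction).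

Step 8
Reactants: 12 2-{2-[8-(methoxymethoxy)-2,2-dimethyl-2H-chromen-6-yl]-2-oxoethoxy}-6-methoxy-4-(methoxymethoxy)benzaldehyde
Product: 13 rac-3-hydroxy-5-methoxy-7-(methoxymethoxy)-3-[8-(methoxymethoxy)-2,2-dimethyl-2H-chromen-6-yl]chroman-4-one
Conditions: 3-benzyl-5-(2-hydroxyethyl)-4-methylthiazolium chloride (20 mol %), DBU (15 mol %), t-BuOH–THF, Ar, 40 °C
Reagents that add atoms: none
Why: The thiazol-2-ylidene set free by DBU adds to the ring A aldehyde and proton transfer gives the enaminol, an acyl anion equivalent at the future C4, which attacks the tethered aryl ketone carbon (future C3); collapse of the adduct expels the carbene and leaves the C4 ketone and the C3 tertiary alcohol. The closest known reaction type is the carbene-catalysed intramolecular crossed aldehyde–ketone benzoin cyclisation of 2-(2-oxoalkoxy)benzaldehydes to 3-hydroxychroman-4-ones. Ring C closes in a 6-exo-trig mode onto the ketone carbonyl. The new C3 stereocentre is formed without control, as a racemate, because substrate and catalyst are achiral, and it is erased in step 9. The step needs the aldehyde as the only donor and the ketone as the only acceptor, which the substrate secures because a ketone cannot form the enaminol and the six-membered closure should outrun any aldehyde dimerisation; the base-mediated aldol closure to a 2-aroylbenzofuran is held back by keeping DBU below the thiazolium loading in a hindered alcohol at 40 °C. The main risk is slow carbene addition to the doubly ortho-oxygenated, electron-rich aldehyde.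

Step 9
Reactants: 13 rac-3-hydroxy-5-methoxy-7-(methoxymethoxy)-3-[8-(methoxymethoxy)-2,2-dimethyl-2H-chromen-6-yl]chroman-4-one
Product: 15 Glycyrrhizaisoflavone B [7-hydroxy-3-(8-hydroxy-2,2-dimethyl-2H-chromen-6-yl)-5-methoxy-4H-chromen-4-one], via free triol 14 (not isolated)
Conditions: conc. HCl, MeOH–THF, 50 °C
Reagents that add atoms: none
Why: Methanolic acid should cleave both MOM acetals by acetal exchange and then effect E1 dehydration, in which ionisation of the tertiary benzylic C3 alcohol is helped by the para ether oxygen of ring B and loss of a C2 proton gives the conjugated 4H-chromen-4-one, removing the C3 stereocentre.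

**Compound list**

1 | 5-methoxyresorcinol (5-methoxybenzene-1,3-diol) | COc1cc(O)cc(O)c1 | starting material
2 | N-[(2,4-dihydroxy-6-methoxyphenyl)methylidene]-N-methylmethanaminium chloride | COc1cc(O)cc(O)c1C=[N+](C)C.[Cl-] | intermediate (not isolated)
3 | 2,4-dihydroxy-6-methoxybenzaldehyde | COc1cc(O)cc(O)c1C=O | intermediate
4 | 2-hydroxy-6-methoxy-4-(methoxymethoxy)benzaldehyde | COCOc1cc(O)c(C=O)c(OC)c1 | intermediate
5 | 3,4-dihydroxyacetophenone | CC(=O)c1ccc(O)c(O)c1 | starting material
6 | 3-chloro-3-methylbut-1-yne | C#CC(C)(C)Cl | starting material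
7 | 1-{3-hydroxy-4-[(2-methylbut-3-yn-2-yl)oxy]phenyl}ethanone | CC(=O)c1ccc(OC(C)(C)C#C)c(O)c1 | intermediate
8 | 1-{3-(methoxymethoxy)-4-[(2-methylbut-3-yn-2-yl)oxy]phenyl}ethanone | CC(=O)c1ccc(OC(C)(C)C#C)c(OCOC)c1 | intermediate
9 | 1-[8-(methoxymethoxy)-2,2-dimethyl-2H-chromen-6-yl]ethanone | CC(=O)c1cc(OCOC)c2OC(C)(C)C=Cc2c1 | intermediate
10 | {1-[8-(methoxymethoxy)-2,2-dimethyl-2H-chromen-6-yl]ethenyl}oxy(trimethyl)silane | C=C(O[Si](C)(C)C)c1cc(OCOC)c2OC(C)(C)C=Cc2c1 | intermediate (not isolated)
11 | 2-bromo-1-[8-(methoxymethoxy)-2,2-dimethyl-2H-chromen-6-yl]ethanone | BrCC(=O)c1cc(OCOC)c2OC(C)(C)C=Cc2c1 | intermediate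
12 | 2-{2-[8-(methoxymethoxy)-2,2-dimethyl-2H-chromen-6-yl]-2-oxoethoxy}-6-methoxy-4-(methoxymethoxy)benzaldehyde | COCOc1cc(OC)c(C=O)c(OCC(=O)c2cc(OCOC)c3OC(C)(C)C=Cc3c2)c1 | intermediate
13 | rac-3-hydroxy-5-methoxy-7-(methoxymethoxy)-3-[8-(methoxymethoxy)-2,2-dimethyl-2H-chromen-6-yl]chroman-4-one | COCOc1cc(OC)c2C(=O)C(O)(c3cc(OCOC)c4OC(C)(C)C=Cc4c3)COc2c1 | intermediate
14 | rac-3,7-dihydroxy-3-(8-hydroxy-2,2-dimethyl-2H-chromen-6-yl)-5-methoxychroman-4-one | COc1cc(O)cc2OCC(O)(c3cc(O)c4c(c3)C=CC(C)(C)O4)C(=O)c12 | intermediate (not isolated)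
15 | Glycyrrhizaisoflavone B | COc1cc(O)cc2occ(-c3cc(O)c4c(c3)C=CC(C)(C)O4)c(=O)c12 | target

**Step count**

Total: 9 steps. Longest linear sequence: 7 steps (steps 3–9, from 3,4-dihydroxyacetophenone 5); the ring A branch contributes steps 1 and 2.

**Steps most likely to fail**

Step 8 (crossed benzoin closure). The carbene may add too slowly to an aldehyde that is flanked by two ortho oxygens and fed by the para acetal oxygen, so that non-conversion or base-induced aldol closure of the ketone α-carbon onto the aldehyde takes over. The fallback changes the design of the donor rather than the conditions: the electron-releasing acetal at O7 is replaced by an electron-withdrawing ester, which should make the aldehyde carbon more electrophilic toward the carbene. It sets out from 3 and 11. Acylation of 3 with pivaloyl chloride and Et3N at the free para hydroxyl should give 4-formyl-3-hydroxy-5-methoxyphenyl pivalate F1. Williamson etherification of F1 with 11 (K2CO3, acetone, rt) gives the pivalate keto-aldehyde F2. The same thiazolium/DBU closure then gives the 7-pivaloyloxy-3-hydroxychroman-4-one F3. Methanolic HCl dehydrates F3 and removes the ring B acetal while the hindered aryl ester should largely survive, giving the 7-O-pivaloyl isoflavone F4. K2CO3 in MeOH then frees the C7 phenol and the sequence comes back to the route at 15.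

Step 9 (dehydration with loss of both acetals). Ionisation at C3 next to the carbonyl may lag behind acetal cleavage, and during the longer heating an acyloin-type rearrangement of the protonated hydroxy ketone or acid addition across the chromene double bond may compete. The fallback separates the two events and dehydrates without acid; it sets out from 13. Treatment with methyl N-(triethylammoniosulfonyl)carbamate (Burgess reagent) in toluene at 60 °C forms the C3 sulfamate ester, which undergoes syn-elimination with a C2 hydrogen to give the bis-MOM isoflavone 5-methoxy-7-(methoxymethoxy)-3-[8-(methoxymethoxy)-2,2-dimethyl-2H-chromen-6-yl]-4H-chromen-4-one F5. A short treatment of this stable chromone with dilute HCl in MeOH at room temperature removes the acetals and returns to the route at 15.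

Step 3 (mono-propargylation of the catechol). Alkylation may occur at the wrong oxygen or at both, or the tertiary chloride may react sluggishly under the weakly basic conditions that selectivity requires. The fallback controls regiochemistry by a protecting-group relay with a well-behaved primary halide; it sets out from 5. Benzyl bromide with Li2CO3 in DMF should give 1-[4-(benzyloxy)-3-hydroxyphenyl]ethanone F6. MOMCl and i-Pr2NEt give 1-[4-(benzyloxy)-3-(methoxymethoxy)phenyl]ethanone F7. Hydrogenolysis (H2, Pd/C, EtOAc, rt) frees O4 to give 1-[4-hydroxy-3-(methoxymethoxy)phenyl]ethanone F8. This single phenol is then propargylated with 6 under forcing copper conditions (CuCl2·2H2O cat., DBU, MeCN, 0 °C), which comes back to the route at 8.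

**Further compounds**

F1 | step 8 | 4-formyl-3-hydroxy-5-methoxyphenyl 2,2-dimethylpropanoate | COc1cc(OC(=O)C(C)(C)C)cc(O)c1C=O
F2 | step 8 | 4-formyl-3-methoxy-5-{2-[8-(methoxymethoxy)-2,2-dimethyl-2H-chromen-6-yl]-2-oxoethoxy}phenyl 2,2-dimethylpropanoate | COc1cc(OC(=O)C(C)(C)C)cc(OCC(=O)c2cc(OCOC)c3OC(C)(C)C=Cc3c2)c1C=O
F3 | step 8 | rac-3-hydroxy-5-methoxy-3-[8-(methoxymethoxy)-2,2-dimethyl-2H-chromen-6-yl]-4-oxochroman-7-yl 2,2-dimethylpropanoate | COc1cc(OC(=O)C(C)(C)C)cc2OCC(O)(c3cc(OCOC)c4OC(C)(C)C=Cc4c3)C(=O)c12
F4 | step 8 | 3-(8-hydroxy-2,2-dimethyl-2H-chromen-6-yl)-5-methoxy-4-oxo-4H-chromen-7-yl 2,2-dimethylpropanoate | COc1cc(OC(=O)C(C)(C)C)cc2occ(-c3cc(O)c4c(c3)C=CC(C)(C)O4)c(=O)c12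
F5 | step 9 | 5-methoxy-7-(methoxymethoxy)-3-[8-(methoxymethoxy)-2,2-dimethyl-2H-chromen-6-yl]-4H-chromen-4-one | COCOc1cc(OC)c2c(=O)c(-c3cc(OCOC)c4OC(C)(C)C=Cc4c3)coc2c1
F6 | step 3 | 1-[4-(benzyloxy)-3-hydroxyphenyl]ethanone | CC(=O)c1ccc(OCc2ccccc2)c(O)c1
F7 | step 3 | 1-[4-(benzyloxy)-3-(methoxymethoxy)phenyl]ethanone | CC(=O)c1ccc(OCc2ccccc2)c(OCOC)c1
F8 | step 3 | 1-[4-hydroxy-3-(methoxymethoxy)phenyl]ethanone | CC(=O)c1ccc(O)c(OCOC)c1
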